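**Retrosynthetic overview**
- Target ⇒ ring alcohol (hydroxy aryl ether) + (R)-2-methylbutanoic acid: ester C–O bond, made last.
- Hydroxy aryl ether ⇒ syn-epoxy aryl ether: the C–CH3 bond at the tertiary oxirane carbon creates the CMe2 group and the carbinol together; epoxy ether ⇒ epoxy alcohol + umbelliferone (aryl ether).
- Epoxy alcohol ⇒ mirror-symmetric (2,6-dimethylcyclohexa-2,5-dienyl)methanol: a hydroxyl-directed, catalyst-controlled mono-epoxidation chooses one of two enantiotopic alkenes and sets both ring stereocentres (key step).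
- Dienyl methanol ⇒ 2,6-dimethylbenzoic acid: Birch dearomatisation, then carboxyl reduction.
- Rings: the carbocycle is the benzene ring of the acid (dearomatised, never built); the oxirane is formed in step 3 and opened in step 5; the coumarin bicycle is bought intact.

Assumption: the SMILES is read as the cis-(1R,5S) ring carrying a (2R)-2-methylbutanoyl group, and (R)-2-methylbutanoic acid is bought as the single enantiomer.

**Step 1**
Reactants: 1 2,6-dimethylbenzoic acid
Product: 2 2,6-dimethylcyclohexa-2,5-diene-1-carboxylic acid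
Conditions: Li (2.5 equiv), NH3(l)/THF, −78 °C; then NH4Cl; evaporate, cold aq. HCl to pH 3
Reagents that add atoms: none
Why: Birch reduction: two electrons from Li give the carboxylate-stabilised ring dianion, which NH3 protonates para and NH4Cl then protonates kinetically at the ipso carbon, a regiochemistry the two methyl groups reinforce (they stay on the surviving C=C bonds), so the aromatic ring is broken to the non-conjugated, mirror-symmetric 2,5-diene with no stereocentre.

**Step 2**
Reactants: 2 2,6-dimethylcyclohexa-2,5-diene-1-carboxylic acid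
Product: 3 (2,6-dimethylcyclohexa-2,5-dien-1-yl)methanol
Conditions: LiAlH4, Et2O, 0 °C → rt; H2O/aq. NaOH work-up
Reagents that add atoms: none
Why: Hydride reduction of the carboxylic acid to the primary alcohol; LiAlH4 leaves the isolated skipped diene alone and the product keeps its mirror plane, so it is the prochiral substrate for the symmetry-breaking step.

**Step 3**
Reactants: 3 (2,6-dimethylcyclohexa-2,5-dien-1-yl)methanol
Product: 4 [(1S,2R,6R)-1,3-dimethyl-7-oxabicyclo[4.1.0]hept-3-en-2-yl]methanol (mono-epoxide, oxirane oxygen cis to the CH2OH arm)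
Conditions: VO(OiPr)3 (2 mol %), C2-symmetric bis-hydroxamic acid ligand N,N'-dihydroxy-N,N'-bis(2,2-diphenylacetyl)-trans-cyclohexane-1,2-diamine (single antipode, 4 mol %), cumene hydroperoxide (1.2 equiv), toluene, 0 °C → rt
Reagents that add atoms: cumene hydroperoxide, CC(C)(OO)c1ccccc1
Why: Proposed new method: the vanadium alkoxide of the homoallylic OH binds the hydroperoxide and can deliver oxygen only to the alkene face syn to the CH2OH arm (this sets the cis relation between the future carbinol and the side chain), while the chiral bis-hydroxamate pocket selects one of the two enantiotopic trisubstituted alkenes, so the ring CH, the oxirane CH and the oxirane quaternary carbon are fixed in one event and the minor enantiomer is skimmed off by faster second epoxidation; the closest known reaction type is the vanadium/bis-hydroxamic acid asymmetric epoxidation of homoallylic alcohols and its use to desymmetrise meso dienyl carbinols, here extended to a cyclohexa-2,5-dienylmethanol, so the sense of induction is not known and the ligand antipode, (R,R) or (S,S), that gives 4 and not its enantiomer must be fixed in a pilot run.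

**Step 4**
Reactants: 4 [(1S,2R,6R)-1,3-dimethyl-7-oxabicyclo[4.1.0]hept-3-en-2-yl]methanol; 5 7-hydroxy-2H-chromen-2-one (umbelliferone)
Product: 6 7-{[(1S,2R,6R)-1,3-dimethyl-7-oxabicyclo[4.1.0]hept-3-en-2-yl]methoxy}-2H-chromen-2-one
Conditions: PPh3, DIAD, THF, 0 °C → rt
Reagents that add atoms: none
Why: Mitsunobu etherification: umbelliferone (pKa about 7.8) protonates the betaine and its phenoxide displaces the primary oxyphosphonium by SN2 at the CH2 group, so no stereocentre is involved, the oxirane survives the neutral conditions, and etherifying before the secondary OH is unveiled avoids cyclodehydration of a cis-1,4-diol to a bridged ether.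

**Step 5**
Reactants: 6 7-{[(1S,2R,6R)-1,3-dimethyl-7-oxabicyclo[4.1.0]hept-3-en-2-yl]methoxy}-2H-chromen-2-one
Product: 7 7-{[(1S,5R)-5-hydroxy-2,6,6-trimethylcyclohex-2-en-1-yl]methoxy}-2H-chromen-2-one (OH cis to the aryloxymethyl arm)
Conditions: Me3Al (4 equiv), CH2Cl2/hexane, −78 → 0 °C; aq. potassium sodium tartrate
Reagents that add atoms: trimethylaluminium, C[Al](C)C
Why: Lewis-acid-mediated alkylative epoxide opening: excess Me3Al (one equivalent is held by the coumarin carbonyl) activates the oxirane, the C–O bond at the tertiary carbon ionises preferentially and a methyl group is transferred there from the face anti to oxygen, which turns that carbon into the non-stereogenic CMe2 and leaves the secondary C–O bond, hence the (R) carbinol cis to the side chain, untouched; the lactone and the trisubstituted alkene do not react with Me3Al at this temperature.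

**Step 6**
Reactants: 7 7-{[(1S,5R)-5-hydroxy-2,6,6-trimethylcyclohex-2-en-1-yl]methoxy}-2H-chromen-2-one; 8 (2R)-2-methylbutanoic acid
Product: 9 (1R,5S)-4,6,6-trimethyl-5-{[(2-oxo-2H-chromen-7-yl)oxy]methyl}cyclohex-3-en-1-yl (2R)-2-methylbutanoate (CNP0199249.1)
Conditions: DCC, DMAP (0.2 equiv), CH2Cl2, 0 °C → rt
Reagents that add atoms: none
Why: Steglich esterification: the activated acyl of 8 acylates the equatorial, neopentyl-type alcohol (the same environment as a triterpenoid 3β-OH) with retention at the carbinol because only the O–H bond is broken, and low temperature with substoichiometric DMAP keeps ketene formation, and thus epimerisation of the (R) α-centre, negligible.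

**Compound list**
1 | 2,6-dimethylbenzoic acid | Cc1cccc(C)c1C(=O)O | starting material
2 | 2,6-dimethylcyclohexa-2,5-diene-1-carboxylic acid | CC1=CCC=C(C)C1C(=O)O | intermediate
3 | (2,6-dimethylcyclohexa-2,5-dien-1-yl)methanol | CC1=CCC=C(C)C1CO | intermediate
4 | [(1S,2R,6R)-1,3-dimethyl-7-oxabicyclo[4.1.0]hept-3-en-2-yl]methanol | OC[C@H]1C(C)=CC[C@H]2O[C@@]12C | intermediate
5 | 7-hydroxy-2H-chromen-2-one (umbelliferone) | O=c1ccc2ccc(O)cc2o1 | starting material
6 | 7-{[(1S,2R,6R)-1,3-dimethyl-7-oxabicyclo[4.1.0]hept-3-en-2-yl]methoxy}-2H-chromen-2-one | O=c1ccc2ccc(OC[C@H]3C(C)=CC[C@H]4O[C@@]34C)cc2o1 | intermediate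
7 | 7-{[(1S,5R)-5-hydroxy-2,6,6-trimethylcyclohex-2-en-1-yl]methoxy}-2H-chromen-2-one | O[C@@H]1CC=C(C)[C@H](COc2ccc3ccc(=O)oc3c2)C1(C)C | intermediate
8 | (2R)-2-methylbutanoic acid | CC[C@@H](C)C(=O)O | starting material
9 | (1R,5S)-4,6,6-trimethyl-5-{[(2-oxo-2H-chromen-7-yl)oxy]methyl}cyclohex-3-en-1-yl (2R)-2-methylbutanoate | CC[C@@H](C)C(=O)O[C@@H]1CC=C(C)[C@H](COc2ccc3ccc(=O)oc3c2)C1(C)C | target

**Totals**
Total step count: 6. Longest linear sequence: 6 steps (1 → 2 → 3 → 4 → 6 → 7 → 9); 5 and 8 are bought and enter in steps 4 and 6.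

**Steps most likely to fail, with fallbacks**

Step 3 (new desymmetrisation: level and sense of induction, over-oxidation or aromatisation of the 1,4-diene). The fallback sets out from 3 and comes back at 7; it breaks the symmetry with a chiral dioxirane instead of a directed metal peroxide. Compound 3 is first etherified with 5 (PPh3, DIAD, THF) to 7-[(2,6-dimethylcyclohexa-2,5-dien-1-yl)methoxy]-2H-chromen-2-one F1. Shi epoxidation (fructose-derived ketone, antipode chosen in a pilot run, KHSO5, K2CO3 buffer, MeCN/dimethoxymethane/water, 0 °C), a reaction type reported to desymmetrise cyclohexa-1,4-dienes, then gives the mono-epoxide anti to the side chain, 7-{[(1R,2R,6S)-1,3-dimethyl-7-oxabicyclo[4.1.0]hept-3-en-2-yl]methoxy}-2H-chromen-2-one F2. Me3Al as in step 5 opens it to the trans alcohol 7-{[(1S,5S)-5-hydroxy-2,6,6-trimethylcyclohex-2-en-1-yl]methoxy}-2H-chromen-2-one F3. Dess–Martin oxidation gives the ketone 7-{[(1S)-2,6,6-trimethyl-5-oxocyclohex-2-en-1-yl]methoxy}-2H-chromen-2-one F4, and NaBH4 in MeOH at −20 °C (axial hydride attack next to CMe2, equatorial OH) corrects the carbinol configuration and returns 7.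

Step 4 (SN2 at a β-branched CH2 flanked by the quaternary oxirane carbon may be slow). The fallback sets out from 4 and comes back at 6; it reverses the polarity of the C–O bond formation so that nothing is displaced at the hindered carbon. Compound 4 is O-arylated with bought 7-bromo-2H-chromen-2-one (O=c1ccc2ccc(Br)cc2o1) using [Pd(allyl)Cl]2, RockPhos, Cs2CO3, toluene, 90 °C, which gives 6 directly. New compounds made: none F0.

Step 5 (methyl transfer may lose to hydride shift or to elimination and aromatisation, or be disturbed by the coumarin). The fallback sets out from 6 and comes back at 7; it builds the quaternary carbon by regiospecific enolate methylation instead of epoxide alkylation. Cp2TiCl (trivalent titanium, made from Cp2TiCl2 and Mn dust, THF, rt) opens the oxirane homolytically at the tertiary carbon, and β-hydrogen loss gives the exocyclic allylic alcohol 7-{[(1S,5R)-5-hydroxy-2-methyl-6-methylidenecyclohex-2-en-1-yl]methoxy}-2H-chromen-2-one F5. Dess–Martin oxidation gives the α-methylene ketone 7-{[(1S)-2-methyl-6-methylidene-5-oxocyclohex-2-en-1-yl]methoxy}-2H-chromen-2-one F6. Conjugate reduction with LiBH(s-Bu)3 (1.05 equiv, THF, −78 °C) generates the enolate only towards the methyl-bearing carbon, and MeI traps it to give the gem-dimethyl ketone 7-{[(1S)-2,6,6-trimethyl-5-oxocyclohex-2-en-1-yl]methoxy}-2H-chromen-2-one F4, the same ketone as in the first fallback. NaBH4 reduction as there returns 7.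

**Further compounds**
F1 | step 3 | 7-[(2,6-dimethylcyclohexa-2,5-dien-1-yl)methoxy]-2H-chromen-2-one | CC1=CCC=C(C)C1COc1ccc2ccc(=O)oc2c1
F2 | step 3 | 7-{[(1R,2R,6S)-1,3-dimethyl-7-oxabicyclo[4.1.0]hept-3-en-2-yl]methoxy}-2H-chromen-2-one | O=c1ccc2ccc(OC[C@H]3C(C)=CC[C@@H]4O[C@]34C)cc2o1
F3 | step 3 | 7-{[(1S,5S)-5-hydroxy-2,6,6-trimethylcyclohex-2-en-1-yl]methoxy}-2H-chromen-2-one | O[C@H]1CC=C(C)[C@H](COc2ccc3ccc(=O)oc3c2)C1(C)C
F4 | step 3 | 7-{[(1S)-2,6,6-trimethyl-5-oxocyclohex-2-en-1-yl]methoxy}-2H-chromen-2-one | O=C1CC=C(C)[C@H](COc2ccc3ccc(=O)oc3c2)C1(C)C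
F0 | step 4 | none | none
F5 | step 5 | 7-{[(1S,5R)-5-hydroxy-2-methyl-6-methylidenecyclohex-2-en-1-yl]methoxy}-2H-chromen-2-one | O[C@@H]1CC=C(C)[C@H](COc2ccc3ccc(=O)oc3c2)C1=C
F6 | step 5 | 7-{[(1S)-2-methyl-6-methylidene-5-oxocyclohex-2-en-1-yl]methoxy}-2H-chromen-2-one | O=C1CC=C(C)[C@H](COc2ccc3ccc(=O)oc3c2)C1=C
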